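**Retrosynthetic overview**

- Feature: in ring C of the isoflavan half, O1 is bonded to an unsubstituted C2H2. C3 carries ring B and C4 carries ring D (through C6 of the naringenin half), and the two aryl groups are trans. O1–C2 with ring A is therefore an aryloxymethyl cation, and C3–C4 with its two aryl groups is an E-stilbene.
- Key disconnection: C2–C3 and C4–C4a are made together in a cationic (4+2) (oxa-Povarov) reaction. Before it, the ring D–vinyl bond comes from a Heck reaction of a 6-iodoflavanone with the ring B styrene.
- Design: the cation source is the pivaloyloxymethyl ether of ring A, because acid splits a methoxymethyl aryl ether the other way (phenol plus MeOCH2+). The flavanone oxygens are benzylated by Mitsunobu reactions, because carbonate bases open the pyranone to the chalcone and erase the flavanone C2. O3' of ring B is a benzyl carbonate, which weakens ring B as a cation stabiliser and still leaves by hydrogenolysis. A substoichiometric chiral Brønsted acid is used, because SnCl4 would chelate the carbonyl and O5.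
- Ring order: rings A, B, D, E (the 4-hydroxyphenyl group) and the pyranone come with the starting materials, and (2S)-naringenin supplies the flavanone C2. Ring C is the only ring formed, in the penultimate step, and a global hydrogenolysis ends the route.

Key step: step 9

Assumption: (2S)-naringenin is taken as the commercially offered single enantiomer and its enantiomeric purity is checked by chiral HPLC before use; the antipode of the chiral acid that exposes the required alkene face in step 9 cannot be predicted and is fixed by one trial with each.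

**Route**

Step 1
Reactants: 1 2,6-dimethoxyphenol
Product: 2 benzyl 2,6-dimethoxyphenyl carbonate
Conditions: CbzCl, Et3N, CH2Cl2, 0 °C to rt
Reagents that add atoms: benzyl chloroformate, O=C(Cl)OCc1ccccc1
Why: O-acylation of a phenol with a chloroformate is routine, and the carbonate steers the next substitution away from the position para to this oxygen, later makes ring B the poorer cation stabiliser and still falls to hydrogenolysis.

Step 2
Reactants: 2 benzyl 2,6-dimethoxyphenyl carbonate
Product: 3 benzyl 3-iodo-2,6-dimethoxyphenyl carbonate
Conditions: NIS (1.0 equiv), TFA (cat), MeCN, rt, dark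
Reagents that add atoms: N-iodosuccinimide, O=C1CCC(=O)N1I
Why: Electrophilic aromatic iodination goes to C3, which is para to one methoxy group and ortho to the other, whereas C4 is only para to the deactivated carbonate oxygen.

Step 3
Reactants: 3 benzyl 3-iodo-2,6-dimethoxyphenyl carbonate
Product: 4 benzyl 3-ethenyl-2,6-dimethoxyphenyl carbonate (ring B styrene)
Conditions: Bu3SnCH=CH2, Pd(PPh3)4 (5 mol %), BHT (trace), toluene, 100 °C
Reagents that add atoms: tributyl(vinyl)stannane, C=C[Sn](CCCC)(CCCC)CCCC
Why: The Stille coupling transfers the vinyl group to the aryl iodide under neutral conditions, so the aryl carbonate, which the aqueous base of a Suzuki vinylation would hydrolyse, survives.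

Step 4
Reactants: 5 (2S)-naringenin
Product: 7 (2S)-7,4'-di-O-benzylnaringenin, via (2S)-7-O-benzylnaringenin 6 (not isolated)
Conditions: BnOH (2.1 equiv), PPh3, DIAD, THF, 0 °C to rt
Reagents that add atoms: benzyl alcohol, OCc1ccccc1
Why: The Mitsunobu etherification alkylates the acidic 7-hydroxyl and then the 4'-hydroxyl while the chelated 5-hydroxyl lags behind, and no free base is present to open the pyranone through the 4'-phenoxide or the C3 enolate, so the flavanone C2 stays S.

Step 5
Reactants: 7 (2S)-7,4'-di-O-benzylnaringenin
Product: 8 (2S)-7,4'-di-O-benzyl-6-iodonaringenin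
Conditions: NIS (1.05 equiv), DMF, rt, dark
Reagents that add atoms: N-iodosuccinimide, O=C1CCC(=O)N1I
Why: Electrophilic aromatic iodination under neutral conditions goes ortho to the free chelated 5-hydroxyl, the strongest activator, so C6 is taken in preference to C8 as is known for 5-hydroxy-7-alkoxyflavonoids, and the site is to be confirmed through the HMBC correlations of the chelated OH proton.

Step 6
Reactants: 8 (2S)-7,4'-di-O-benzyl-6-iodonaringenin
Product: 9 (2S)-5,7,4'-tri-O-benzyl-6-iodonaringenin
Conditions: BnOH (1.5 equiv), PPh3, DIAD, THF (1 M), 0 to 40 °C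
Reagents that add atoms: benzyl alcohol, OCc1ccccc1
Why: The Mitsunobu etherification is known to alkylate chelated ortho-hydroxyaryl ketones once no freer phenol competes, the ortho iodine raises the acidity of the hydroxyl, and nothing basic enough to enolise C3 and open the pyranone is present, so the flavanone C2 stays S.

Step 7
Reactants: 9 (2S)-5,7,4'-tri-O-benzyl-6-iodonaringenin; 4 benzyl 3-ethenyl-2,6-dimethoxyphenyl carbonate
Product: 10 (2S)-5,7,4'-tri-O-benzyl-6-[(E)-2-(3-benzyloxycarbonyloxy-2,4-dimethoxyphenyl)ethenyl]naringenin
Conditions: Pd2(dba)3 (2.5 mol %), P(t-Bu)3 (10 mol %), Cy2NMe (1.2 equiv), 4 (1.3 equiv), dioxane, rt to 50 °C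
Reagents that add atoms: none
Why: In this Mizoroki–Heck reaction the bulky electron-rich phosphine lets zerovalent palladium insert into the hindered C–I bond near room temperature, syn insertion at the terminal alkene carbon and syn β-hydride elimination give the E-stilbene, and the weak tertiary amine at low temperature leaves the flavanone C2 and the carbonate alone.

Step 8
Reactants: 11 3-(benzyloxy)phenol
Product: 12 [3-(benzyloxy)phenoxy]methyl pivalate
Conditions: ClCH2OPiv, Cs2CO3, DMF, 0 °C to rt
Reagents that add atoms: chloromethyl pivalate, CC(C)(C)C(=O)OCCl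
Why: Williamson-type O-alkylation of a phenoxide with chloromethyl pivalate is the known way to aryl pivaloyloxymethyl ethers, the bulky acyl group suppresses acyl transfer to the phenoxide, and the product carries the future C2 with a leaving group better than the aryloxide.

Step 9
Reactants: 10 (2S)-5,7,4'-tri-O-benzyl-6-[(E)-2-(3-benzyloxycarbonyloxy-2,4-dimethoxyphenyl)ethenyl]naringenin; 12 [3-(benzyloxy)phenoxy]methyl pivalate
Product: 15 protected (3R,4S)-chroman, via aryloxymethyl cation 13 (not isolated), via C4 benzylic cation 14 (not isolated)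
Conditions: BINOL-derived imidodiphosphorimidate (IDPi) Brønsted acid with N-triflyl core and an open 3,3'-aryl pocket (10 mol %, antipode chosen by trial), 12 (2.5 equiv, added over 6 h), 5 Å MS, CH2Cl2, −40 °C; Et3N quench; chromatography to remove the (3S,4R) diastereomer
Reagents that add atoms: none
Why: Proposed new method: the acid protonates the pivalate carbonyl of 12 and pivalic acid leaves, the only productive direction of ionisation because the carboxylate is the better leaving group and the alternative acyloxymethyl cation is far less stabilised, so the cationic 2-oxadiene 13 is paired with the chiral anion; a formaldehyde-derived aryl oxocarbenium ion, a stilbene partner and face control by the counteranion are all without precedent, the closest known reaction types being the racemic SnCl4-promoted oxa-Povarov reaction of aldehyde-derived aryl oxocarbenium ions with styrenes, the IDPi-catalysed Prins reaction of aryl alkenes with formaldehyde and the ionisation of lactol acetates by the same acids. The alkene carbon bearing ring B attacks the CH2 of 13 (C2–C3 bond) and leaves cation 14 at C4, where the two benzyloxy groups (ortho) and the pyranone oxygen (para) of ring D stabilise it and the flavanone carbonyl hangs on a position meta to the site, whereas ring B offers only its 4'-methoxy group fully, its 2'-methoxy group being twisted by two neighbours and its 3'-carbonate withdrawing inductively. Ring C then closes by a 6-(enolendo)-exo-trig Friedel–Crafts attack of the ring A carbon ortho to O1 and para to the benzyloxy group (C4–C4a bond), the position between the two oxygens being more hindered, and loss of the proton returns the catalyst. C3 is set by the alkene face that the chiral anion leaves open (Re at the carbon bearing ring B gives 3R), and C4 follows from C3 because suprafacial addition to the E alkene, or stepwise closure through the chair-like arrangement with both aryl groups pseudo-equatorial, gives the 3,4-trans product and hence 4S; the flavanone 2S centre is too remote to influence either, but it turns the unwanted (3S,4R) product into a diastereomer that chromatography removes. The step needs chemoselectivity for the alkene over C8 of ring D, over ring B and over the arene of 12 itself, which rests on the donor-conjugated double bond being the most nucleophilic π system, on the slow addition of 12 and on the deactivation of ring B and of 12 by their acyloxy groups. Only a tenth of an equivalent of acid is present, so most of the flavanone carbonyl stays uncomplexed, ring D keeps its donor strength and the O5 benzyl ether is not cleaved by chelation as it would be with SnCl4.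

Step 10
Reactants: 15 protected (3R,4S)-chroman
Product: 16 target
Conditions: H2 (1 atm), 10% Pd/C, EtOAc–EtOH, rt
Reagents that add atoms: none
Why: Catalytic hydrogenolysis removes the four benzyl ethers and the benzyl carbonate (with loss of CO2) in neutral medium, in which neither the flavanone C2, prone to ring opening in base once the 4'-hydroxyl is free, nor C3 and C4 of ring C can epimerise, and the electron-rich aryl ketone is not reduced at atmospheric pressure.

**Compound list**

1 | 2,6-dimethoxyphenol | COc1cccc(OC)c1O | starting material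
2 | benzyl 2,6-dimethoxyphenyl carbonate | COc1cccc(OC)c1OC(=O)OCc1ccccc1 | intermediate
3 | benzyl 3-iodo-2,6-dimethoxyphenyl carbonate | COc1ccc(I)c(OC)c1OC(=O)OCc1ccccc1 | intermediate
4 | benzyl 3-ethenyl-2,6-dimethoxyphenyl carbonate | COc1ccc(C=C)c(OC)c1OC(=O)OCc1ccccc1 | intermediate
5 | (2S)-naringenin | O=C1C[C@@H](c2ccc(O)cc2)Oc2cc(O)cc(O)c12 | starting material
6 | (2S)-7-O-benzylnaringenin (not isolated) | O=C1C[C@@H](c2ccc(O)cc2)Oc2cc(OCc3ccccc3)cc(O)c12 | intermediate
7 | (2S)-7,4'-di-O-benzylnaringenin | O=C1C[C@@H](c2ccc(OCc3ccccc3)cc2)Oc2cc(OCc3ccccc3)cc(O)c12 | intermediate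
8 | (2S)-7,4'-di-O-benzyl-6-iodonaringenin | O=C1C[C@@H](c2ccc(OCc3ccccc3)cc2)Oc2cc(OCc3ccccc3)c(I)c(O)c12 | intermediate
9 | (2S)-5,7,4'-tri-O-benzyl-6-iodonaringenin | O=C1C[C@@H](c2ccc(OCc3ccccc3)cc2)Oc2cc(OCc3ccccc3)c(I)c(OCc3ccccc3)c12 | intermediate
10 | (2S)-5,7,4'-tri-O-benzyl-6-[(E)-2-(3-benzyloxycarbonyloxy-2,4-dimethoxyphenyl)ethenyl]naringenin | COc1ccc(/C=C/c2c(OCc3ccccc3)cc3c(c2OCc2ccccc2)C(=O)C[C@@H](c2ccc(OCc4ccccc4)cc2)O3)c(OC)c1OC(=O)OCc1ccccc1 | intermediate
11 | 3-(benzyloxy)phenol | Oc1cccc(OCc2ccccc2)c1 | starting material
12 | [3-(benzyloxy)phenoxy]methyl pivalate | CC(C)(C)C(=O)OCOc1cccc(OCc2ccccc2)c1 | intermediate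
13 | [3-(benzyloxy)phenyl]oxymethylium, the aryloxymethyl cation (not isolated) | C=[O+]c1cccc(OCc2ccccc2)c1 | intermediate
14 | (3R)-configured benzylic cation at C4, C2–C3 bond formed, ring C still open (not isolated) | COc1ccc([C@H](COc2cccc(OCc3ccccc3)c2)[CH+]c2c(OCc3ccccc3)cc3c(c2OCc2ccccc2)C(=O)C[C@@H](c2ccc(OCc4ccccc4)cc2)O3)c(OC)c1OC(=O)OCc1ccccc1 | intermediate
15 | protected (3R,4S)-chroman | COc1ccc([C@@H]2COc3cc(OCc4ccccc4)ccc3[C@H]2c2c(OCc3ccccc3)cc3c(c2OCc2ccccc2)C(=O)C[C@@H](c2ccc(OCc4ccccc4)cc2)O3)c(OC)c1OC(=O)OCc1ccccc1 | intermediate
16 | CNP0267463.1 | COc1ccc([C@@H]2COc3cc(O)ccc3[C@H]2c2c(O)cc3c(c2O)C(=O)C[C@@H](c2ccc(O)cc2)O3)c(OC)c1O | target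

**Step count**

Total step count: 10. Longest linear sequence: 6 (steps 4, 5, 6, 7, 9, 10).

**Steps most likely to fail**

1. Step 9, the labelled step.
   - What may go wrong: the cation source may condense with itself. The cation may substitute C8 of ring D or ring B instead of adding to the alkene. The stilbene may bond through the carbon bearing ring D. The acid may protonate the stilbene. The large substrate may sit outside the chiral pocket, so that the two faces are not told apart.
   - Fallback (known chemistry, sets out from 1 and 7, comes back at 16): ring C is taken from a chromanone, and the bond from C4 to ring D is made by a dehydrative Friedel–Crafts reaction.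
   - Compound 1 would be benzylated (BnBr, K2CO3, acetone) to 2-(benzyloxy)-1,3-dimethoxybenzene F1. F1 would be brominated (NBS, MeCN) to 2-(benzyloxy)-4-bromo-1,3-dimethoxybenzene F2.
   - Commercial 7-hydroxychroman-4-one would be benzylated in the same way to 7-(benzyloxy)chroman-4-one F3.
   - Palladium-catalysed ketone α-arylation of F3 with F2 (Pd2(dba)3, P(t-Bu)3, NaOt-Bu, toluene) should give the configurationally labile racemic 7-(benzyloxy)-3-[3-(benzyloxy)-2,4-dimethoxyphenyl]chroman-4-one F4.
   - Asymmetric transfer hydrogenation with dynamic kinetic resolution (RuCl[(R,R)-TsDPEN](p-cymene), HCO2H–Et3N) should give (3R,4R)-7-(benzyloxy)-3-[3-(benzyloxy)-2,4-dimethoxyphenyl]chroman-4-ol F5.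
   - Ionisation of F5 with substoichiometric BF3·OEt2 (CH2Cl2, −20 °C) in the presence of 7 should lead to attack of the flavanone, ortho to its free 5-hydroxyl, on the face of the cyclic cation anti to ring B.
   - This should give the benzylated (3R,4S)-chroman F6. Any C8-linked isomer would be removed by chromatography.
   - Hydrogenolysis of F6 as in step 10 gives 16.

2. Step 7.
   - What may go wrong: oxidative addition and insertion may be slow at the doubly ortho-substituted iodide. The arylpalladium intermediate may close onto the phenyl ring of a flanking benzyl ether. Zerovalent palladium may attack the benzyl carbonate. The flavanone C2 may erode if heating becomes necessary.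
   - Fallback (sets out from 9, comes back at 10): the polarity of the coupling is reversed.
   - Base-free Stille vinylation of 9 (Bu3SnCH=CH2, Pd(PPh3)4, toluene, 80 °C) should give (2S)-5,7,4'-tri-O-benzyl-6-ethenylnaringenin F7.
   - F7 is then the alkene partner in a room-temperature Heck reaction with the unhindered ring B iodide 3 (Pd2(dba)3, P(t-Bu)3, Cy2NMe, dioxane). The arylpalladium species then has only methoxy neighbours, and the product is 10.

3. Step 6.
   - What may go wrong: the chelated hydroxyl, flanked by iodine and the carbonyl group, may react too slowly with the benzyloxyphosphonium ion, so that the reagents are consumed unproductively.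
   - Fallback (sets out from 8, comes back at 16): O5 is silylated instead of benzylated.
   - TBSOTf and 2,6-lutidine (CH2Cl2, 0 °C) should give (2S)-7,4'-di-O-benzyl-5-O-(tert-butyldimethylsilyl)-6-iodonaringenin F8.
   - The Heck reaction of step 7 with 4 should give the 5-O-silyl E-stilbene F9.
   - The reaction of step 9 with 12 should give the 5-O-silyl (3R,4S)-chroman F10.
   - Et3N·3HF (THF, rt) should free the 5-hydroxyl under non-basic conditions to give the 5-hydroxy (3R,4S)-chroman F11.
   - Hydrogenolysis of F11 as in step 10 gives 16.

**Further compounds**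

F1 | step 9 | 2-(benzyloxy)-1,3-dimethoxybenzene | COc1cccc(OC)c1OCc1ccccc1
F2 | step 9 | 2-(benzyloxy)-4-bromo-1,3-dimethoxybenzene | COc1ccc(Br)c(OC)c1OCc1ccccc1
F3 | step 9 | 7-(benzyloxy)chroman-4-one | O=C1CCOc2cc(OCc3ccccc3)ccc12
F4 | step 9 | racemic 7-(benzyloxy)-3-[3-(benzyloxy)-2,4-dimethoxyphenyl]chroman-4-one | COc1ccc(C2COc3cc(OCc4ccccc4)ccc3C2=O)c(OC)c1OCc1ccccc1
F5 | step 9 | (3R,4R)-7-(benzyloxy)-3-[3-(benzyloxy)-2,4-dimethoxyphenyl]chroman-4-ol | COc1ccc([C@@H]2COc3cc(OCc4ccccc4)ccc3[C@@H]2O)c(OC)c1OCc1ccccc1
F6 | step 9 | benzylated (3R,4S)-chroman | COc1ccc([C@@H]2COc3cc(OCc4ccccc4)ccc3[C@H]2c2c(OCc3ccccc3)cc3c(c2O)C(=O)C[C@@H](c2ccc(OCc4ccccc4)cc2)O3)c(OC)c1OCc1ccccc1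
F7 | step 7 | (2S)-5,7,4'-tri-O-benzyl-6-ethenylnaringenin | C=Cc1c(OCc2ccccc2)cc2c(c1OCc1ccccc1)C(=O)C[C@@H](c1ccc(OCc3ccccc3)cc1)O2
F8 | step 6 | (2S)-7,4'-di-O-benzyl-5-O-(tert-butyldimethylsilyl)-6-iodonaringenin | O=C1C[C@@H](c2ccc(OCc3ccccc3)cc2)Oc2cc(OCc3ccccc3)c(I)c(O[Si](C)(C)C(C)(C)C)c12
F9 | step 6 | 5-O-silyl E-stilbene, (2S)-7,4'-di-O-benzyl-5-O-(tert-butyldimethylsilyl)-6-[(E)-2-(3-benzyloxycarbonyloxy-2,4-dimethoxyphenyl)ethenyl]naringenin | COc1ccc(/C=C/c2c(OCc3ccccc3)cc3c(c2O[Si](C)(C)C(C)(C)C)C(=O)C[C@@H](c2ccc(OCc4ccccc4)cc2)O3)c(OC)c1OC(=O)OCc1ccccc1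
F10 | step 6 | 5-O-silyl (3R,4S)-chroman | COc1ccc([C@@H]2COc3cc(OCc4ccccc4)ccc3[C@H]2c2c(OCc3ccccc3)cc3c(c2O[Si](C)(C)C(C)(C)C)C(=O)C[C@@H](c2ccc(OCc4ccccc4)cc2)O3)c(OC)c1OC(=O)OCc1ccccc1
F11 | step 6 | 5-hydroxy (3R,4S)-chroman | COc1ccc([C@@H]2COc3cc(OCc4ccccc4)ccc3[C@H]2c2c(OCc3ccccc3)cc3c(c2O)C(=O)C[C@@H](c2ccc(OCc4ccccc4)cc2)O3)c(OC)c1OC(=O)OCc1ccccc1
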